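**Retrosynthetic overview**
1. No ring is built. Rings A, B and C and the (S) centre at C2 are bought together in (2S)-naringenin. Only the C6–CH3 and C8–prenyl bonds are made, always under neutral or acidic conditions so that ring C never opens.
2. Target ⇒ its 7,4'-diacetate (acidic methanolysis as the last step).
3. C8–prenyl bond ⇒ domino [3,3]/[3,3] aromatic Claisen–Cope rearrangement of the 5-O-prenyl ether. The C6 methyl blocks the ortho stop, so the prenyl group reaches C8 un-inverted.
4. 5-O-prenyl ether ⇒ Mitsunobu coupling of prenol with the chelated 5-OH of 6-methylnaringenin 7,4'-diacetate.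
5. C6–CH3 ⇒ Stille methylation of the 6-iodide ⇒ 5-OH-directed iodination of naringenin 7,4'-diacetate ⇒ (2S)-naringenin.

Assumption: (2S)-(−)-naringenin 1 (citrus- or fermentation-derived) is bought as the single enantiomer. Its ee is confirmed by chiral HPLC on receipt and re-checked at 2, 9 and 10.

**Step 1**
Reactants: 1 (2S)-naringenin
Product: 2 (2S)-naringenin 7,4'-diacetate (5-OH free)
Conditions: Ac2O (2.1 equiv), pyridine, 0 °C to rt, 4 h
Reagents that add atoms: acetic anhydride, CC(=O)OC(C)=O
Why: Selective O-acetylation works because the 7- and 4'-phenols acylate fast while the 5-OH is hydrogen-bonded to the C4 carbonyl, and capping both acidic phenols in this weakly basic medium shuts off the retro-oxa-Michael/quinone-methide opening of ring C, so the bought (S) centre is carried on unchanged.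

**Step 2**
Reactants: 2 (2S)-naringenin 7,4'-diacetate
Product: 3 (2S)-6-iodonaringenin 7,4'-diacetate
Conditions: NIS (1.05 equiv), TFA (10 mol %), MeCN, 0 °C to rt, dark
Reagents that add atoms: N-iodosuccinimide, O=C1CCC(=O)N1I
Why: In this electrophilic aromatic iodination the free chelated 5-OH of a 5-hydroxy-7-O-substituted flavonoid directs the iodonium source to its ortho carbon C6 (also para to O1) rather than to C8, ring B is switched off as its acetate, and the base-free medium leaves C2 untouched.

**Step 3**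
Reactants: 3 (2S)-6-iodonaringenin 7,4'-diacetate
Product: 4 (2S)-6-methylnaringenin 7,4'-diacetate
Conditions: SnMe4 (3 equiv), Pd2(dba)3 (2.5 mol %), AsPh3 (20 mol %), NMP, sealed tube, 70 °C
Reagents that add atoms: tetramethyltin, C[Sn](C)(C)C
Why: Stille cross-coupling (oxidative addition of the aryl iodide to zerovalent palladium, methyl transfer from tin, reductive elimination) needs no base, so the aryl acetates, the free 5-OH, the ketone and the base-labile C2 centre all survive.

**Step 4**
Reactants: 4 (2S)-6-methylnaringenin 7,4'-diacetate; 5 prenol (3-methylbut-2-en-1-ol)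
Product: 6 (2S)-6-methyl-5-O-prenylnaringenin 7,4'-diacetate
Conditions: PPh3 (1.5 equiv), DIAD (1.5 equiv), THF (0.5 M), 0 °C to rt
Reagents that add atoms: none
Why: Mitsunobu etherification uses the only free phenol (5-OH, acidic enough for the betaine) to displace the activated primary allylic oxyphosphonium in an SN2 sense, and no base strong enough to deprotonate C3 is present, so neither the acetates nor C2 are affected.

**Step 5**
Reactants: 6 (2S)-6-methyl-5-O-prenylnaringenin 7,4'-diacetate
Product: 9 (2S)-6-methyl-8-prenylnaringenin 7,4'-diacetate, via ortho-dienone 7 (not isolated), via para-dienone 8 (not isolated)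
Conditions: Eu(fod)3 (10 mol %; fod = 6,6,7,7,8,8,8-heptafluoro-2,2-dimethyl-3,5-octanedionate), acid-free PhCl, 85 °C, Ar, 16 h
Reagents that add atoms: none
Why: In this domino aromatic Claisen–Cope (para-Claisen) rearrangement, trivalent europium chelated between the C4 carbonyl and O5 speeds the first [3,3] shift to C6, the C6 methyl forbids rearomatisation of 7, a second [3,3] (Cope) shift across C7=C8 puts the un-inverted prenyl group on C8, and 8 enolises irreversibly to the chelated phenol, which erases the transient C6 and C8 centres without ever involving C2.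

**Step 6**
Reactants: 9 (2S)-6-methyl-8-prenylnaringenin 7,4'-diacetate
Product: 10 (2S)-6-methyl-8-prenylnaringenin
Conditions: HCl (0.5 M in MeOH), 35 °C, HPLC-monitored; then pH 6 phosphate buffer, EtOAc
Reagents that add atoms: none
Why: Acid-catalysed transesterification removes both aryl acetates without ever forming the phenoxides that open ring C (which would racemise C2 and swap the 6- and 8-substituents), and dilute methanolic HCl at this temperature is too mild to cyclise the prenyl group onto the 7-OH.

**Compound list**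
1 | (2S)-naringenin, (2S)-5,7-dihydroxy-2-(4-hydroxyphenyl)chroman-4-one | Oc1cc(O)c2c(c1)O[C@H](c1ccc(O)cc1)CC2=O | starting material
2 | (2S)-naringenin 7,4'-diacetate | CC(=O)Oc1cc(O)c2c(c1)O[C@H](c1ccc(OC(C)=O)cc1)CC2=O | intermediate
3 | (2S)-6-iodonaringenin 7,4'-diacetate | CC(=O)Oc1c(I)c(O)c2c(c1)O[C@H](c1ccc(OC(C)=O)cc1)CC2=O | intermediate
4 | (2S)-6-methylnaringenin 7,4'-diacetate | CC(=O)Oc1c(C)c(O)c2c(c1)O[C@H](c1ccc(OC(C)=O)cc1)CC2=O | intermediate
5 | prenol, 3-methylbut-2-en-1-ol | CC(C)=CCO | starting material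
6 | (2S)-6-methyl-5-O-prenylnaringenin 7,4'-diacetate | CC(=O)Oc1c(C)c(OCC=C(C)C)c2c(c1)O[C@H](c1ccc(OC(C)=O)cc1)CC2=O | intermediate
7 | ortho-dienone, (2S)-7-acetoxy-2-(4-acetoxyphenyl)-6-methyl-6-(2-methylbut-3-en-2-yl)-2,3-dihydrochromene-4,5(6H)-dione, both C6 epimers | O1[C@H](c3ccc(OC(C)=O)cc3)CC(=O)C2=C1C=C(OC(C)=O)C(C)(C(C)(C)C=C)C2=O | intermediate (not isolated)
8 | para-dienone, (2S)-7-acetoxy-2-(4-acetoxyphenyl)-6-methyl-8-(3-methylbut-2-enyl)-2,3-dihydrochromene-4,5(8H)-dione, both C8 epimers | O1[C@H](c3ccc(OC(C)=O)cc3)CC(=O)C2=C1C(CC=C(C)C)C(OC(C)=O)=C(C)C2=O | intermediate (not isolated)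
9 | (2S)-6-methyl-8-prenylnaringenin 7,4'-diacetate | CC(=O)Oc1c(C)c(O)c2c(c1CC=C(C)C)O[C@H](c1ccc(OC(C)=O)cc1)CC2=O | intermediate
10 | (2S)-6-methyl-8-prenylnaringenin | CC(C)=CCc1c(O)c(C)c(O)c2c1O[C@H](c1ccc(O)cc1)CC2=O | target

**Total step count:** 6. **Longest linear sequence:** 6 steps (1 → 10).

**Three steps most likely to fail**

Step 2. The iodination may go to C8, go twice, or stall on the acetate-deactivated ring A, and a wrong or labile iodide also ruins step 3. The fallback runs from 2 back to 4 and replaces halogenation plus cross-coupling by an ortho-specific [2,3]-sigmatropic one-carbon transfer. Me2S/NCS in CH2Cl2 at −25 °C converts the only free phenol of 2 into the aryloxydimethylsulfonium chloride F1. Et3N (1.1 equiv, −25 °C) deprotonates it to the sulfonium ylide F2. This shifts [2,3] onto C6, the only ortho carbon that bears hydrogen, to give the 6H-dienone F3. Enolisation gives (2S)-6-(methylthiomethyl)naringenin 7,4'-diacetate F4. Neutral-washed Raney Ni in EtOH/acetone at rt then cleaves both C–S bonds and gives 4.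

Step 4. The 5-OH of 4 is chelated and now flanked by the C6 methyl, so the Mitsunobu coupling with prenol may be too slow. The fallback runs from 4 back to 9. It brings in the smaller allyl group by a different bond-forming mode and builds the prenyl terminus afterwards. Allyl tert-butyl carbonate with Pd(PPh3)4 (5 mol %) in THF at 40 °C performs a Tsuji–Trost O-allylation through a π-allyl complex of divalent palladium, with base formed only in situ. This gives (2S)-5-O-allyl-6-methylnaringenin 7,4'-diacetate F5. Eu(fod)3 in PhCl at 110 °C runs the same Claisen–Cope relay through the 6-allyl-6-methyl ortho-dienone F6 and the 8-allyl para-dienone F7 to (2S)-8-allyl-6-methylnaringenin 7,4'-diacetate F8. Cross-metathesis with excess 2-methyl-2-butene (second-generation Grubbs catalyst, 5 mol %, CH2Cl2, 40 °C) converts the allyl into the prenyl group and gives 9.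

Step 5. Ether cleavage back to 4 with loss of isoprene, or an incomplete Cope stage, may outrun the domino process. The fallback runs from 4 to 10 and moves the migrating group to O7 as a reverse-prenyl ether, so that one ortho-Claisen shift is enough. HCl (0.5 M in MeOH) at 35 °C frees (2S)-6-methylnaringenin F9. tert-Butyl 2-methylbut-3-en-2-yl carbonate (1.0 equiv) with Pd(PPh3)4 (5 mol %) in THF at 0 °C etherifies the most acidic phenol, the 7-OH, at the tertiary allyl terminus. This gives (2S)-7-O-(1,1-dimethylallyl)-6-methylnaringenin F10. Warming in toluene at 90–110 °C triggers the [3,3] shift to C8 (C6 is blocked) through the 8H-dienone F11, whose enolisation gives 10 directly.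

**Further compounds**
F1 | step 2 | (2S)-7,4'-diacetoxy-flavanon-5-yloxy(dimethyl)sulfonium chloride | CC(=O)Oc1cc(O[S+](C)C)c2c(c1)O[C@H](c1ccc(OC(C)=O)cc1)CC2=O.[Cl-]
F2 | step 2 | sulfonium ylide of F1 | CC(=O)Oc1cc(O[S+](C)[CH2-])c2c(c1)O[C@H](c1ccc(OC(C)=O)cc1)CC2=O
F3 | step 2 | 6H-dienone, (2S)-7-acetoxy-2-(4-acetoxyphenyl)-6-(methylthiomethyl)-2,3-dihydrochromene-4,5(6H)-dione, both C6 epimers | O1[C@H](c3ccc(OC(C)=O)cc3)CC(=O)C2=C1C=C(OC(C)=O)C(CSC)C2=O
F4 | step 2 | (2S)-6-(methylthiomethyl)naringenin 7,4'-diacetate | CC(=O)Oc1c(CSC)c(O)c2c(c1)O[C@H](c1ccc(OC(C)=O)cc1)CC2=O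
F5 | step 4 | (2S)-5-O-allyl-6-methylnaringenin 7,4'-diacetate | CC(=O)Oc1c(C)c(OCC=C)c2c(c1)O[C@H](c1ccc(OC(C)=O)cc1)CC2=O
F6 | step 4 | 6-allyl-6-methyl ortho-dienone, both C6 epimers | O1[C@H](c3ccc(OC(C)=O)cc3)CC(=O)C2=C1C=C(OC(C)=O)C(C)(CC=C)C2=O
F7 | step 4 | 8-allyl para-dienone, both C8 epimers | O1[C@H](c3ccc(OC(C)=O)cc3)CC(=O)C2=C1C(CC=C)C(OC(C)=O)=C(C)C2=O
F8 | step 4 | (2S)-8-allyl-6-methylnaringenin 7,4'-diacetate | CC(=O)Oc1c(C)c(O)c2c(c1CC=C)O[C@H](c1ccc(OC(C)=O)cc1)CC2=O
F9 | step 5 | (2S)-6-methylnaringenin | Oc1c(C)c(O)c2c(c1)O[C@H](c1ccc(O)cc1)CC2=O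
F10 | step 5 | (2S)-7-O-(1,1-dimethylallyl)-6-methylnaringenin | C=CC(C)(C)Oc1c(C)c(O)c2c(c1)O[C@H](c1ccc(O)cc1)CC2=O
F11 | step 5 | 8H-dienone, (2S)-5-hydroxy-2-(4-hydroxyphenyl)-6-methyl-8-(3-methylbut-2-enyl)-2,3-dihydrochromene-4,7(8H)-dione, both C8 epimers | O1[C@H](c3ccc(O)cc3)CC(=O)C2=C1C(CC=C(C)C)C(=O)C(C)=C2O
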